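Ring A hides an acyloin: C2 (acetoxy) and C3 (ketone) are neighbouring oxygenated carbons, bounded by C1H2 and quaternary C4. The plan therefore cuts C2–C3. The precursor is a ring B cyclohexane carrying a C10 acetate arm (C1–C2) and a C5 isobutyrate arm (C4–C3), trans and diequatorial, plus the C8 methylidene and the silylated axial C9 hydroxymethyl group. Sodium and Me3SiCl join the two ester carbons in one operation: C2–C3 forms, ring A closes as a trans-decalin, and both oxygens arrive at the final oxidation level as a 2,3-bis(silyloxy)alkene whose ends differ sterically because of C4. Absolute configuration comes from (S)-carvone, whose isopropenyl group is later excised.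

Key step: step 9

Remark on numbering and configuration: drimane numbering is used for every intermediate (ring A = C1–C5 and C10; ring B = C5–C10; C11 on C9; C12 on C8). The target is read as 2R,5S,9S,10R. It is a trans-decalin with the C10 methyl and the C2 acetoxy group on one face, and H5 and the axial C9–CH2OAr arm on the other.
Assumption: the C8 epimers of 10 and the peroxy-carbon epimers of 7 are not separated, because both centres vanish in the next operation.

Step 1
Reactants: 1 (S)-(+)-carvone; 2 1-methoxy-2-methyl-1-(trimethylsilyloxy)prop-1-ene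
Product: 3 methyl 2-methyl-2-[(1S,5S)-2-methyl-5-(prop-1-en-2-yl)-3-(trimethylsilyloxy)cyclohex-2-en-1-yl]propanoate
Conditions: Ph3CSbCl6 (5 mol %), CH2Cl2, −78 °C; pyridine quench
Reagents that add atoms: none
Why: Mukaiyama–Michael addition: the trityl cation activates the enone, the ketene acetal attacks C5 axially on the ring face opposite the C7 isopropenyl group (setting C5 as S, trans to it), and silyl transfer stores the C9–C10 enolate regiospecifically as its silyl ether.

Step 2
Reactants: 3 Michael adduct silyl enol ether; 4 methyl bromoacetate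
Product: 6 methyl 2-[(1S,2R,5S)-2-(2-methoxy-2-oxoethyl)-2-methyl-3-oxo-5-(prop-1-en-2-yl)cyclohexyl]-2-methylpropanoate, via benzyltrimethylammonium enolate 5 (not isolated)
Conditions: BnMe3NF, 4 Å MS, THF, −20 °C → rt
Reagents that add atoms: none
Why: Fluoride-induced regiospecific alkylation of a silyl enol ether: allylic 1,2-strain against the C10 methyl pushes the bulky C5 side chain into an axial position, so enolate 5 takes up bromoacetate at C10 on the opposite face and the quaternary centre (R) forms with the two ester arms trans.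

Step 3
Reactants: 6 isopropenyl keto diester
Product: 8 methyl 2-[(1S,2R)-2-(2-methoxy-2-oxoethyl)-2-methyl-3-oxocyclohexyl]-2-methylpropanoate, via α-methoxy hydroperoxide 7 (not isolated)
Conditions: O3, MeOH, −78 °C; then PhSH, FeSO4·7H2O, −78 °C → rt
Reagents that add atoms: none
Why: Hydrodealkenylation (ozonolysis in methanol, then divalent iron and a thiol): one-electron reduction of 7 gives an alkoxy radical that loses methyl acetate by β-scission, and the secondary C7 radical abstracts hydrogen from PhSH, so the control element is deleted while ketone, esters, C5 and C10 stay untouched.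

Step 4
Reactants: 8 keto diester
Product: 10 methyl 2-[(1S,2R)-2-(2-methoxy-2-oxoethyl)-2-methyl-3-oxo-4-[(trimethylsilyl)methyl]cyclohexyl]-2-methylpropanoate (C8 epimers), via lithium enolate 9 (not isolated)
Conditions: LiN(iPr)2, THF, −78 °C; then Me3SiCH2OTf, −78 → −20 °C
Reagents that add atoms: (trimethylsilyl)methyl trifluoromethanesulfonate, C[Si](C)(C)COS(=O)(=O)C(F)(F)F
Why: Kinetic enolate alkylation: C10 is quaternary, so the ketone can enolise only towards C8 and does so faster than the neopentyl-type ester CH2 is deprotonated, and the primary triflate is reactive enough to alkylate carbon at low temperature before proton exchange sets in.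

Step 5
Reactants: 10 β-silyl ketone
Product: 12 methyl 2-[(1S,2R)-2-(2-methoxy-2-oxoethyl)-2-methyl-3-(trifluoromethylsulfonyloxy)-4-[(trimethylsilyl)methyl]cyclohex-3-en-1-yl]-2-methylpropanoate, via potassium enolate 11 (not isolated)
Conditions: KN(SiMe3)2, THF, −78 → −40 °C; then PhNTf2, −78 → 0 °C
Reagents that add atoms: N-phenylbis(trifluoromethanesulfonimide), O=S(=O)(N(c1ccccc1)S(=O)(=O)C(F)(F)F)C(F)(F)F
Why: Enol triflate formation: the single remaining α-hydrogen (C8) allows only one enolate, whose O-sulfonylation next to a quaternary carbon has close analogy in 2,2,6-trisubstituted cyclohexanones, and the C8 stereocentre is erased.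

Step 6
Reactants: 12 enol triflate
Product: 13 methyl 2-[(1S,2S)-2-(2-methoxy-2-oxoethyl)-2-methyl-4-[(trimethylsilyl)methyl]cyclohex-3-en-1-yl]-2-methylpropanoate
Conditions: Pd(OAc)2 (cat.), PPh3, HCO2H, Et3N, DMF, 60 °C
Reagents that add atoms: none
Why: Palladium-catalysed formate reduction of a vinyl triflate: oxidative addition to zerovalent palladium, decarboxylation of the formate ligand and reductive elimination replace OTf by H with the C8=C9 bond held in place, and the amine-buffered medium spares the allylsilane and the esters.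

Step 7
Reactants: 13 allylsilane
Product: 15 methyl 2-[(1S,2R,3S)-3-(hydroxymethyl)-2-(2-methoxy-2-oxoethyl)-2-methyl-4-methylidenecyclohexyl]-2-methylpropanoate, via dimethylaluminium alkoxide 14 (not isolated)
Conditions: (CH2O)n, Me2AlCl, CH2Cl2, −78 → −20 °C; cold aq. NaHCO3
Reagents that add atoms: formaldehyde (from paraformaldehyde), C=O
Why: Hosomi–Sakurai reaction (SE2′ hydroxymethylation): complexed formaldehyde attacks C9, the γ-carbon of the allylsilane, on the face opposite the pseudoaxial C10 methyl, the β-silyl cation at C8 loses Me3Si to give the C8=C12 methylidene, and C9 (S) is thereby set with C11 axial and trans to that methyl, while Me2AlCl scavenges the protons that would cause protodesilylation.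

Step 8
Reactants: 15 homoallylic alcohol
Product: 16 methyl 2-[(1S,2R,3S)-3-{[(tert-butyldimethylsilyl)oxy]methyl}-2-(2-methoxy-2-oxoethyl)-2-methyl-4-methylidenecyclohexyl]-2-methylpropanoate (seco ring A diester)
Conditions: TBSOTf, 2,6-lutidine, CH2Cl2, −78 °C
Reagents that add atoms: tert-butyldimethylsilyl trifluoromethanesulfonate, CC(C)(C)[Si](C)(C)OS(=O)(=O)C(F)(F)F
Why: Silyl ether formation under fast, cold and weakly basic conditions, run on freshly prepared 15 because C11–OH and the C1–C2 arm are cis on ring B and would otherwise drift to a δ-lactone that ties C2 away from C3.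

Step 9
Reactants: 16 seco ring A diester
Product: 18 (5S,9S,10R)-11-(tert-butyldimethylsilyloxy)-2,3-bis(trimethylsilyloxy)drima-2,8(12)-diene, via ring A 2,3-dione 17 (not isolated)
Conditions: Na (sand, 5 equiv), Me3SiCl (6 equiv), toluene, 110 °C, slow addition of 16
Reagents that add atoms: chlorotrimethylsilane, C[Si](C)(C)Cl
Why: Sodium passes single electrons to both ester carbonyls, the C2 and C3 ketyl radical anions combine, two methoxides leave to give dione 17, and two more electrons produce the enediolate, which Me3SiCl caps on both oxygens while it also removes methoxide as MeOSiMe3. This is the Rühlmann (chlorosilane-trapping) form of the acyloin condensation, well established for adipate-type diesters including α,α-dimethyl-substituted ones. Ring A closes as a six-membered carbocycle by intramolecular reductive carbonyl–carbonyl coupling, with both C=O bonds exocyclic to the forming ring, and because the two arms sit trans-diequatorial on ring B only the trans-decalin can result. No stereocentre is created, and C5, C9 and C10 carry no hydrogen α to a carbonyl, so they pass through unchanged. The selectivity required is chemoselectivity: the isolated C8 methylidene and the alkyl silyl ether should not be reduced by sodium in toluene, and scavenging of methoxide suppresses the competing Dieckmann closure of C1 onto C3. Quaternary C4 leaves the two silyloxy carbons sterically unequal, which step 10 uses.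

Step 10
Reactants: 18 bis(silyloxy)octalin
Product: 20 (5S,9S,10R)-2-acetoxy-11-(tert-butyldimethylsilyloxy)-3-(trimethylsilyloxy)drima-2,8(12)-diene, via lithium C2 enolate 19 (not isolated)
Conditions: MeLi (1 equiv), THF, −30 → 0 °C; then cannulated into Ac2O, THF, −78 °C
Reagents that add atoms: acetic anhydride, CC(=O)OC(C)=O
Why: Cleavage of a silyl enol ether with MeLi followed by O-acetylation of the lithium enolate in excess anhydride: the O2 silicon, flanked only by C1H2, is more accessible than the O3 silicon beside the C4 gem-dimethyl group, C-acylation would have to occur at fully substituted C3, and both the lithium aggregate and the incoming acetyl group prefer the less hindered O2 even if silyl migration equilibrates the enolates.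

Step 11
Reactants: 20 enol acetate silyl enol ether
Product: 22 (2R,5S,9S,10R)-2-acetoxy-11-hydroxydrim-8(12)-en-3-one, via keto acetate TBS ether 21 (not isolated)
Conditions: HF·pyridine, pyridine, THF, −20 °C → rt
Reagents that add atoms: none
Why: Fluoride-assisted protodesilylation with kinetic ketonisation: loss of Me3Si from O3 and protonation of C2 on the face opposite the syn-axial C10 and C4 methyl groups places the acetoxy group on the methyl face (C2 = R, the less stable axial epimer), the buffered acidic medium avoids a free enolate and hence acetyl migration, and the same reagent then cleaves the primary TBS ether.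

Step 12
Reactants: 22 hydroxy keto acetate; 23 isofraxidin (7-hydroxy-6,8-dimethoxycoumarin)
Product: 24 (2R,5S,9S,10R)-2-acetoxy-11-[(6,8-dimethoxy-2-oxo-2H-chromen-7-yl)oxy]drim-8(12)-en-3-one (target, CNP0183157.1)
Conditions: PPh3, DIAD, THF, 0 °C → rt
Reagents that add atoms: none
Why: Mitsunobu etherification: the acidic 7-OH of 23 protonates the betaine and its phenoxide displaces the C11 oxyphosphonium ion in an SN2 process at a primary carbon, under essentially neutral conditions that leave the epimerisable C2 centre, the acetate and the coumarin lactone alone.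

Compound list
1 | (S)-(+)-carvone | CC1=CC[C@@H](CC1=O)C(C)=C | starting material
2 | 1-methoxy-2-methyl-1-(trimethylsilyloxy)prop-1-ene | COC(O[Si](C)(C)C)=C(C)C | starting material
3 | Michael adduct, C9–C10 trimethylsilyl enol ether (C5 S, C7 S) | C[Si](C)(C)OC1=C(C)[C@@H](C(C)(C)C(=O)OC)C[C@H](C(C)=C)C1 | intermediate
4 | methyl bromoacetate | COC(=O)CBr | starting material
5 | benzyltrimethylammonium C9–C10 enolate | C[N+](C)(C)Cc1ccccc1.[O-]C1=C(C)[C@@H](C(C)(C)C(=O)OC)C[C@H](C(C)=C)C1 | intermediate
6 | C7-isopropenyl keto diester (C5 S, C10 R, C7 S) | O=C1C[C@@H](C(C)=C)C[C@H](C(C)(C)C(=O)OC)[C@@]1(C)CC(=O)OC | intermediate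
7 | α-methoxy hydroperoxide at the former isopropenyl carbon (that carbon undefined) | O=C1C[C@@H](C(C)(OC)OO)C[C@H](C(C)(C)C(=O)OC)[C@@]1(C)CC(=O)OC | intermediate
8 | C9 keto diester (C5 S, C10 R) | O=C1CCC[C@H](C(C)(C)C(=O)OC)[C@@]1(C)CC(=O)OC | intermediate
9 | lithium C8–C9 enolate of 8 | [Li]OC1=CCC[C@H](C(C)(C)C(=O)OC)[C@@]1(C)CC(=O)OC | intermediate
10 | C8-(trimethylsilylmethyl) keto diester (C8 undefined) | O=C1C(C[Si](C)(C)C)CC[C@H](C(C)(C)C(=O)OC)[C@@]1(C)CC(=O)OC | intermediate
11 | potassium C8–C9 enolate of 10 | [K]OC1=C(C[Si](C)(C)C)CC[C@H](C(C)(C)C(=O)OC)[C@@]1(C)CC(=O)OC | intermediate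
12 | C9 enol triflate | O=S(=O)(OC1=C(C[Si](C)(C)C)CC[C@H](C(C)(C)C(=O)OC)[C@@]1(C)CC(=O)OC)C(F)(F)F | intermediate
13 | allylsilane, C8=C9 with C12H2SiMe3 (C5 S, C10 S) | C1=C(C[Si](C)(C)C)CC[C@H](C(C)(C)C(=O)OC)[C@@]1(C)CC(=O)OC | intermediate
14 | dimethylaluminium C11 alkoxide | C=C1CC[C@H](C(C)(C)C(=O)OC)[C@@](C)(CC(=O)OC)[C@H]1CO[Al](C)C | intermediate
15 | C11 alcohol, C8 methylidene diester (C5 S, C9 S, C10 R) | C=C1CC[C@H](C(C)(C)C(=O)OC)[C@@](C)(CC(=O)OC)[C@H]1CO | intermediate
16 | seco ring A diester, C11 TBS ether | C=C1CC[C@H](C(C)(C)C(=O)OC)[C@@](C)(CC(=O)OC)[C@H]1CO[Si](C)(C)C(C)(C)C | intermediate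
17 | ring A 2,3-dione | C=C1CC[C@@H]2C(C)(C)C(=O)C(=O)C[C@@]2(C)[C@H]1CO[Si](C)(C)C(C)(C)C | intermediate
18 | 2,3-bis(trimethylsilyloxy)octalin | C=C1CC[C@@H]2C(C)(C)C(O[Si](C)(C)C)=C(O[Si](C)(C)C)C[C@@]2(C)[C@H]1CO[Si](C)(C)C(C)(C)C | intermediate
19 | lithium C2 enolate, O3 still silylated | C=C1CC[C@@H]2C(C)(C)C(O[Si](C)(C)C)=C(O[Li])C[C@@]2(C)[C@H]1CO[Si](C)(C)C(C)(C)C | intermediate
20 | 2-acetoxy-3-(trimethylsilyloxy)-2-ene | C=C1CC[C@@H]2C(C)(C)C(O[Si](C)(C)C)=C(OC(C)=O)C[C@@]2(C)[C@H]1CO[Si](C)(C)C(C)(C)C | intermediate
21 | (2R)-2-acetoxy-3-ketone, C11 TBS ether | C=C1CC[C@@H]2C(C)(C)C(=O)[C@H](OC(C)=O)C[C@@]2(C)[C@H]1CO[Si](C)(C)C(C)(C)C | intermediate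
22 | (2R)-2-acetoxy-3-ketone, C11 alcohol | C=C1CC[C@@H]2C(C)(C)C(=O)[C@H](OC(C)=O)C[C@@]2(C)[C@H]1CO | intermediate
23 | isofraxidin | COc1cc2ccc(=O)oc2c(OC)c1O | starting material
24 | target CNP0183157.1 | C=C1CC[C@@H]2C(C)(C)C(=O)[C@H](OC(C)=O)C[C@@]2(C)[C@H]1COc1c(OC)cc2ccc(=O)oc2c1OC | target

Total step count: 12. Longest linear sequence: 12 steps (1 → 24).

Steps most likely to fail

Step 9 (key step). The neopentyl C3 ester may accept electrons and couple too slowly. Base-induced Dieckmann closure of C1 onto C3, or plain reductive cleavage of the esters, could then overtake ring closure. The fallback sets out from 16 and returns at 20. It keeps the C2–C3 bond construction but turns it into a pinacol coupling of aldehydes.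
- LiAlH4 in Et2O reduces both esters of 16 to the seco diol F1.
- Swern oxidation gives the seco dialdehyde F2.
- SmI2 in THF closes ring A as the 2,3-diol F3. Its two carbinol centres are oxidised away next, so their configuration is irrelevant.
- A double Swern oxidation gives the dione as its only possible enol, the diosphenol F4.
- Ac2O and pyridine give the diosphenol acetate F5.
- Conjugate reduction with [(Ph3P)CuH]6 in the presence of Me3SiCl places hydride on C1 and traps the C3 enolate, which is 20.

Step 10. MeLi may attack the two silicon atoms with little discrimination, or the silyl group may wander from O3 to O2 in enolate 19. Either process would put the acetate on O3. The fallback sets out from 18 and returns at 21. It lets the site of carbon protonation, not attack at silicon, decide the regiochemistry.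
- Citric acid in MeOH at 0 °C should protonate the enediol ether at the less hindered C2, on the face opposite the methyl groups, and strip both Me3Si groups to give the 2-hydroxy 3-ketone F6.
- F6 is acetylated at once (Ac2O, pyridine, 0 °C) to 21.
- The TBS ether of 21 is then cleaved with HF·pyridine as in the second half of step 11.

Step 11. Three processes threaten C2: poor facial selectivity in the ketonisation, acetyl migration in the transient enol, and epimerisation of the axial acetate to its equatorial epimer during the slower TBS cleavage. The fallback sets out from 18 and returns at 21. It sets C2 by hydride delivery instead of proton delivery.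
- Enolate 19, made as in step 10, is quenched with AcOH at −78 °C instead of Ac2O to give the 3-silyloxy 2-ketone F7.
- LiAlH(OtBu)3 in THF attacks the C2 carbonyl from the face opposite the two syn-axial methyl groups and gives the axial 2-alcohol F8.
- Ac2O, Et3N and 4-(dimethylamino)pyridine give the 2-acetate F9.
- Pyridinium p-toluenesulfonate in MeOH at 0 °C removes only the Me3Si ether to give the 3-hydroxy 2-acetate F10.
- Dess–Martin oxidation of C3–OH gives 21, which needs only a short HF·pyridine treatment to reach 22.

Further compounds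
F1 | step 9 | 11-O-TBS 2,3-secodrim-8(12)-ene-2,3-diol (C5, C9, C10 as in 16) | C=C1CC[C@H](C(C)(C)CO)[C@@](C)(CCO)[C@H]1CO[Si](C)(C)C(C)(C)C
F2 | step 9 | 11-O-TBS 2,3-secodrim-8(12)-ene-2,3-dial | C=C1CC[C@H](C(C)(C)C=O)[C@@](C)(CC=O)[C@H]1CO[Si](C)(C)C(C)(C)C
F3 | step 9 | 11-O-TBS drim-8(12)-ene-2,3-diol (C2 and C3 undefined) | C=C1CC[C@@H]2C(C)(C)C(O)C(O)C[C@@]2(C)[C@H]1CO[Si](C)(C)C(C)(C)C
F4 | step 9 | 11-O-TBS 2-hydroxydrima-1,8(12)-dien-3-one (diosphenol) | C=C1CC[C@@H]2C(C)(C)C(=O)C(O)=C[C@@]2(C)[C@H]1CO[Si](C)(C)C(C)(C)C
F5 | step 9 | 11-O-TBS 2-acetoxydrima-1,8(12)-dien-3-one | C=C1CC[C@@H]2C(C)(C)C(=O)C(OC(C)=O)=C[C@@]2(C)[C@H]1CO[Si](C)(C)C(C)(C)C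
F6 | step 10 | (2R)-11-O-TBS 2-hydroxydrim-8(12)-en-3-one | C=C1CC[C@@H]2C(C)(C)C(=O)[C@H](O)C[C@@]2(C)[C@H]1CO[Si](C)(C)C(C)(C)C
F7 | step 11 | (3S)-11-O-TBS 3-(trimethylsilyloxy)drim-8(12)-en-2-one | C=C1CC[C@@H]2C(C)(C)[C@H](O[Si](C)(C)C)C(=O)C[C@@]2(C)[C@H]1CO[Si](C)(C)C(C)(C)C
F8 | step 11 | (2R,3S)-11-O-TBS 3-(trimethylsilyloxy)drim-8(12)-en-2-ol | C=C1CC[C@@H]2C(C)(C)[C@H](O[Si](C)(C)C)[C@H](O)C[C@@]2(C)[C@H]1CO[Si](C)(C)C(C)(C)C
F9 | step 11 | (2R,3S)-11-O-TBS 2-acetoxy-3-(trimethylsilyloxy)drim-8(12)-ene | C=C1CC[C@@H]2C(C)(C)[C@H](O[Si](C)(C)C)[C@H](OC(C)=O)C[C@@]2(C)[C@H]1CO[Si](C)(C)C(C)(C)C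
F10 | step 11 | (2R,3S)-11-O-TBS 2-acetoxydrim-8(12)-en-3-ol | C=C1CC[C@@H]2C(C)(C)[C@H](O)[C@H](OC(C)=O)C[C@@]2(C)[C@H]1CO[Si](C)(C)C(C)(C)C
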